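**Plan**

- Numbering used below (elemane type): ring C5–C10 (C10 quaternary with methyl C14 and vinyl C1=C2; C9 CH2; C8 O-acyl; C7 bears C11(=C13)–C12O2H; C6 OH; C5 bears C4(=C15)–C3H2OH); acyl chain C1'–C4'.
- Late disconnections: the C12 acid and C11=C13 come from a C7 malonate (decarboxylative Mannich methylenation); the C8 ester from a 1,3-anti diol and a chiral-pool acid; the C10 vinyl and C5 2-propenyl groups from ethenolysis of a cis-fused cyclobutene (C1=C4).
- Central disconnection: ring bonds C9–C10 and C5–C6 are cut together, as a [4+2] addition of 4-silyloxy-2-pyranone (C6–C7–C8–C9, with a CO2 bridge from C9 to O6) to 3-methylcyclobut-2-enone (C10=C5, C4=O, C1).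
- Enabling feature: ring carbons C6–C7–C8–C9 carry oxygen at C6 and C8, which is the pattern of a 4-oxy-2-pyranone once C9 bears a carboxyl tied to O6 (lost later as CO2 from the β-keto acid); C10 and C5 carry cis vinyl and 2-propenyl groups, the two halves of a cyclobutene.
- Forward order of rings: cyclobutenone ([2+2]) → six-membered carbocycle with temporary lactone bridge and fused four-membered ring (key step) → C7 malonate → lactone bridge removed → four-membered ring opened → ester → malonate unveiled and methylenated under a C6 silyl ether → acid, then fluoride deprotection.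
- Stereochemistry: C10, C5, C6 from the cycloaddition (cis ring alkene, endo rule, lactone bridge; absolute sense from a chiral oxazaborolidinium Lewis acid); C7 from exo attack on the bicyclic enol ether; C8 from hydroxyl-directed reduction; C3' from (R)-1,2,4-butanetriol acetonide.

Key step: step 4

Assumption: 4-hydroxy-2H-pyran-2-one, di-tert-butyl bromomalonate and (R)-2-(2,2-dimethyl-1,3-dioxolan-4-yl)ethanol are taken as catalogue chemicals, and the free cis-γ-hydroxy acid target is taken to be stable enough for isolation at pH 4–6 below 25 °C.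

**Step 1**
Reactants: 1 propyne; 2 trichloroacetyl chloride
Product: 4 4,4-dichloro-3-methylcyclobut-2-en-1-one, via dichloroketene 3 (not isolated)
Conditions: Zn(Cu), Et2O/DME, 25 °C
Reagents that add atoms: none
Why: Dichloroketene, formed in the flask by zinc dechlorination of the acid chloride, should add to the alkyne in a thermal [2+2] ketene–alkyne cycloaddition in which the carbonyl carbon bonds to the terminal alkyne carbon; no stereocentre is formed.

**Step 2**
Reactants: 4 4,4-dichloro-3-methylcyclobut-2-en-1-one
Product: 5 3-methylcyclobut-2-en-1-one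
Conditions: Zn, AcOH, TMEDA, EtOH, 0 °C → rt
Reagents that add atoms: none
Why: Zinc in buffered acetic acid should reduce both α-C–Cl bonds (reductive dehalogenation of an α,α-dichloroketone) and leave the strained enone intact, as in the standard preparation of 3-alkylcyclobutenones.

**Step 3**
Reactants: 6 4-hydroxy-2H-pyran-2-one
Product: 7 4-[(tert-butyldimethylsilyl)oxy]-2H-pyran-2-one
Conditions: TBSCl, imidazole, CH2Cl2, 0 °C → rt
Reagents that add atoms: tert-butyldimethylsilyl chloride, CC(C)(C)[Si](C)(C)Cl
Why: O-Silylation of the vinylogous acid at O4 should give the 2-pyranone tautomer of the silyl ether, an electron-rich diene whose C3 is a silyl enol ether carbon.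

**Step 4**
Reactants: 7 4-[(tert-butyldimethylsilyl)oxy]-2H-pyran-2-one; 5 3-methylcyclobut-2-en-1-one
Product: 8 endo cycloadduct (lactone-bridged C7=C8 silyl enol ether cis-fused at C5–C10 to the cyclobutanone)
Conditions: (S)-3,3-diphenyl-1-(o-tolyl)tetrahydro-1H,3H-pyrrolo[1,2-c][1,3,2]oxazaborole·AlBr3 (20 mol %), CH2Cl2, −78 → −30 °C, 7 added over 6 h
Reagents that add atoms: none
Why: Proposed new method: the AlBr3-activated oxazaborolidine binds the cyclobutenone carbonyl and lowers the LUMO of the strained C=C, so that C3 of the 4-silyloxy-2-pyranone (the nucleophilic diene terminus, β to the silyloxy group) attacks the methyl-bearing β-carbon (future C10) while C6 of the pyranone bonds to the α-carbon (future C5) in one concerted but asynchronous [4+2] event; the closest known reaction types are oxazaborolidinium-catalysed Diels–Alder additions of 2-silyloxy-1,3-dienes to 2-cycloalkenones, uncatalysed additions of cyclobutenone to oxygenated dienes and pressure-promoted additions of 2-pyranones to enones. The carbocycle C5–C6–C7–C8–C9–C10 closes by intermolecular suprafacial/suprafacial cycloaddition (no tether), which at the same time turns the pyranone into the C9–CO–O–C6 lactone bridge (2-oxabicyclo[2.2.2]octene) and leaves the four-membered ring cis-fused at C5–C10. C10 and C5 keep the cis geometry of the ring alkene (methyl and H5 on one face), C6 and C9 are fixed relative to each other by the lactone bridge, and the endo rule (ketone carbonyl under the diene) puts the four-membered ring on the face opposite to that bridge, so that O6 ends up trans to the C5–C4 bond and cis to the C10 methyl as in the target. The absolute sense is set by the catalyst, which shields one face of the bound enone; the (S)-catalyst is the first choice by analogy with 2-cycloalkenones and its mirror image is used if the sense found is the opposite one. The step needs regioselectivity (C9 to C10 and not to C5), secured by the matched polarity of the silyl enol ether carbon and the enone β-carbon, endo selectivity, secured by secondary orbital overlap and by the methyl group preferring the exo side, and turnover in the presence of the Lewis basic pyranone carbonyl, secured by slow addition of 7 so that the small share of catalyst bound to the far more reactive enone carries the reaction.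

**Step 5**
Reactants: 8 endo cycloadduct
Product: 9 cyclobutenyl triflate (C1=C4–OTf)
Conditions: KN(SiMe3)2, PhNTf2, THF, −78 °C
Reagents that add atoms: N-phenylbis(trifluoromethanesulfonimide), O=S(=O)(N(c1ccccc1)S(=O)(=O)C(F)(F)F)C(F)(F)F
Why: Kinetic deprotonation of the cyclobutanone at its CH2 (C1) and O-sulfonylation of the enolate (enol triflate formation) should win over reaction at the hindered ring-fusion CH (C5), while the lactone α-carbon C9 is a bridgehead that cannot enolise.

**Step 6**
Reactants: 9 cyclobutenyl triflate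
Product: 10 cyclobutenylmethanol (C4–CH2OH)
Conditions: Bu3SnCH2OH, Pd(PPh3)4 (5 mol %), LiCl, 1,4-dioxane, 60 °C
Reagents that add atoms: (tributylstannyl)methanol, CCCC[Sn](CCCC)(CCCC)CO
Why: Stille coupling of the alkenyl triflate should transfer the hydroxymethyl group (future C3) to C4, oxidative addition to the triflate outpacing ionisation of the bridged allylic lactone, whose anti face is covered by the four-membered ring; no stereocentre is touched.

**Step 7**
Reactants: 10 cyclobutenylmethanol
Product: 11 primary TBS ether of 10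
Conditions: TBSCl, imidazole, DMF, 0 °C → rt
Reagents that add atoms: tert-butyldimethylsilyl chloride, CC(C)(C)[Si](C)(C)Cl
Why: Standard silylation of the primary allylic alcohol, so that the silyl bromide released in step 8 finds no free hydroxyl and only ring hydroxyls are free in step 15.

**Step 8**
Reactants: 11 primary TBS ether; 12 di-tert-butyl bromomalonate
Product: 13 bicyclic C8 ketone carrying the exo C7 di-tert-butyl malonate
Conditions: fac-Ir(ppy)3 (1 mol %), 2,6-lutidine, MeCN, blue LEDs, rt
Reagents that add atoms: none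
Why: Photoredox radical alkylation of a silyl enol ether: the electrophilic malonyl radical should add to C7 on the face syn to the lactone bridge (the other face is covered by the endo cyclobutene and its CH2OTBS group), and oxidation and desilylation of the α-silyloxy radical give the C8 ketone, so C7 is set cis to O6.

**Step 9**
Reactants: 13 bicyclic C8 ketone
Product: 15 hydroxy ketone (C6–OH; C8=O; C9H2), via ring-opened β-keto acid 14 (not isolated)
Conditions: LiOH (2.5 equiv), THF/H2O, 0 °C; then 1 M HCl to pH 3–4, 30 °C
Reagents that add atoms: none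
Why: Saponification of the bridged lactone should give a β-keto acid that loses CO2 on mild acidification (β-keto acid decarboxylation), while the malonate, deprotonated first, keeps the neighbouring C7–H from enolising, so C6 and C7 are retained.

**Step 10**
Reactants: 15 hydroxy ketone
Product: 16 1,3-anti diol (C6–OH; C8–OH)
Conditions: Me4NBH(OAc)3, MeCN/AcOH (1:1), −30 °C
Reagents that add atoms: none
Why: Evans–Saksena reduction: the C6 hydroxyl binds the triacetoxyborohydride and delivers hydride to C8 on its own face, which should give the 1,3-anti diol with the C8 hydroxyl trans to O6 and to the C7 substituent.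

**Step 11**
Reactants: 16 1,3-anti diol
Product: 17 ring-opened diol (C10 vinyl; C5 3-silyloxyprop-1-en-2-yl)
Conditions: second-generation Grubbs catalyst RuCl2(=CHPh)(PCy3)(H2IMes) (5 mol %), ethylene (1 atm), CH2Cl2, rt
Reagents that add atoms: ethylene, C=C
Why: Ring-opening metathesis with ethylene (ethenolysis), driven by release of cyclobutene strain, should turn C1=C4 into the C10 vinyl group and the C5 2-propenyl unit with the cis relation at C10 and C5 untouched.

**Step 12**
Reactants: 18 (R)-2-(2,2-dimethyl-1,3-dioxolan-4-yl)ethanol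
Product: 19 (R)-2-(2,2-dimethyl-1,3-dioxolan-4-yl)acetaldehyde
Conditions: Dess–Martin periodinane, pyridine, CH2Cl2, 0 °C → rt
Reagents that add atoms: none
Why: Dess–Martin oxidation of the primary alcohol should stop at the aldehyde and leave the acetonide and its stereocentre untouched.

**Step 13**
Reactants: 19 (R)-2-(2,2-dimethyl-1,3-dioxolan-4-yl)acetaldehyde
Product: 20 2-[(4R)-2,2-dimethyl-1,3-dioxolan-4-yl]prop-2-enal
Conditions: CH2=NMe2+ I−, Et3N, CH2Cl2, rt
Reagents that add atoms: N,N-dimethylmethyleneiminium iodide, C=[N+](C)C.[I-]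
Why: Mannich reaction of the aldehyde with the iminium salt followed by loss of dimethylamine (α-methylenation of an aldehyde) should give the 2-substituted acrolein; the dioxolane stereocentre is not involved.

**Step 14**
Reactants: 20 2-[(4R)-2,2-dimethyl-1,3-dioxolan-4-yl]prop-2-enal
Product: 21 2-[(4R)-2,2-dimethyl-1,3-dioxolan-4-yl]prop-2-enoic acid
Conditions: NaClO2, NaH2PO4, 2-methyl-2-butene, t-BuOH/H2O, 0 °C
Reagents that add atoms: sodium chlorite, [Na+].[O-]Cl=O
Why: Pinnick oxidation should convert the enal to the acrylic acid without touching the alkene, 2-methyl-2-butene taking up the hypochlorite.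

**Step 15**
Reactants: 17 ring-opened diol; 21 2-[(4R)-2,2-dimethyl-1,3-dioxolan-4-yl]prop-2-enoic acid
Product: 22 C8 ester (C6–OH free)
Conditions: 21, 2,4,6-trichlorobenzoyl chloride, Et3N, THF; then 17, DMAP, toluene, rt
Reagents that add atoms: none
Why: Yamaguchi esterification through the mixed anhydride should acylate the C8 hydroxyl, which has one CH2 neighbour, in preference to the C6 hydroxyl, which is flanked by the two branched carbons C5 and C7; C8 keeps its configuration.

**Step 16**
Reactants: 22 C8 ester
Product: 25 C6-O-silyl acrylic acid, via silyl ether bis(silyl ester) 23 (not isolated), via C6-O-silyl malonic acid 24 (not isolated)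
Conditions: t-BuMe2SiOTf (5 equiv), 2,6-lutidine, CH2Cl2, −20 °C → rt; THF/pH 7 buffer, rt; then CH2=NMe2+ I−, Et3N, MeCN, rt → 40 °C
Reagents that add atoms: tert-butyldimethylsilyl trifluoromethanesulfonate, CC(C)(C)[Si](C)(C)OS(=O)(=O)C(F)(F)F; N,N-dimethylmethyleneiminium iodide, C=[N+](C)C.[I-]
Why: The silyl triflate should first silylate the C6 hydroxyl in the cold and then, at rt, turn both tert-butyl esters into silyl esters with loss of isobutene; the buffer hydrolyses only the silyl esters, and the Mannich base of the freed malonic acid loses CO2 and dimethylamine (decarboxylative Mannich methylenation) to give the C11=C13 acrylic acid while the side-chain diol is still an acetonide and O6 sits under a silyl ether robust enough for the acid of step 17.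

**Step 17**
Reactants: 25 C6-O-silyl acrylic acid
Product: 26 triol acid (C6–OTBS kept)
Conditions: AcOH/THF/H2O (3:1:1), 40 °C
Reagents that add atoms: none
Why: Acid-catalysed hydrolysis should remove the terminal acetonide and the primary allylic silyl ether, while the secondary silyl ether at C6, flanked by two branched carbons, hydrolyses far more slowly and so keeps O6 from closing the γ-lactone onto C12 in the only acidic step of the end game; the C8 ester and the alkenes are stable.

**Step 18**
Reactants: 26 triol acid
Product: 27 target, 2-[(1S,2S,3S,4S,6S)-6-{[(3R)-3,4-dihydroxy-2-methylidenebutanoyl]oxy}-4-ethenyl-2-hydroxy-3-(3-hydroxyprop-1-en-2-yl)-4-methylcyclohexyl]prop-2-enoic acid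
Conditions: HF·pyridine, pyridine, THF, 0 °C → rt; pH 5 buffer work-up
Reagents that add atoms: none
Why: Fluoride-driven desilylation in pyridine-buffered HF·pyridine should free the last hydroxyl close to neutrality, which avoids both acid-promoted lactonisation of O6 onto C12 and base-promoted lactonisation of the side-chain 4'-hydroxyl.

**Compound list**

1 | propyne | CC#C | starting material
2 | trichloroacetyl chloride | ClC(Cl)(Cl)C(Cl)=O | starting material
3 | dichloroketene | ClC(Cl)=C=O | intermediate
4 | 4,4-dichloro-3-methylcyclobut-2-en-1-one | CC1=CC(=O)C1(Cl)Cl | intermediate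
5 | 3-methylcyclobut-2-en-1-one | CC1=CC(=O)C1 | intermediate
6 | 4-hydroxy-2H-pyran-2-one | O=C1C=C(O)C=CO1 | starting material
7 | 4-[(tert-butyldimethylsilyl)oxy]-2H-pyran-2-one | O=C1C=C(O[Si](C)(C)C(C)(C)C)C=CO1 | intermediate
8 | endo cycloadduct: C7=C8 enol ether with 8-OTBS, lactone bridge C9–C(=O)–O–C6, cyclobutanone (C4=O, C1H2) cis-fused at C5–C10 on the face opposite the bridge, C10 methyl and H5 on the bridge face; C5, C6, C10 as in 27 | C2[C@]1(C)[C@@H]3C(O[Si](C)(C)C(C)(C)C)=C[C@@H](OC3=O)[C@@H]1C2=O | intermediate
9 | cyclobutenyl triflate of 8 (C1=C4, C4–OTf; other centres as in 8) | C=2[C@]1(C)[C@@H]3C(O[Si](C)(C)C(C)(C)C)=C[C@@H](OC3=O)[C@@H]1C2OS(=O)(=O)C(F)(F)F | intermediate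
10 | cyclobutenylmethanol (C4–CH2OH; other centres as in 8) | C=2[C@]1(C)[C@@H]3C(O[Si](C)(C)C(C)(C)C)=C[C@@H](OC3=O)[C@@H]1C2CO | intermediate
11 | primary TBS ether of 10 | C=2[C@]1(C)[C@@H]3C(O[Si](C)(C)C(C)(C)C)=C[C@@H](OC3=O)[C@@H]1C2CO[Si](C)(C)C(C)(C)C | intermediate
12 | di-tert-butyl bromomalonate (di-tert-butyl 2-bromopropanedioate) | CC(C)(C)OC(=O)C(Br)C(=O)OC(C)(C)C | starting material
13 | bicyclic C8 ketone, lactone bridge intact, C7 di-tert-butyl malonate on the bridge face (cis to O6) | C=2[C@]1(C)[C@@H]3C(=O)[C@@H](C(C(=O)OC(C)(C)C)C(=O)OC(C)(C)C)[C@@H](OC3=O)[C@@H]1C2CO[Si](C)(C)C(C)(C)C | intermediate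
14 | ring-opened β-keto acid (C9–CO2H cis to C6–OH) | C=2[C@]1(C)[C@@H](C(=O)O)C(=O)[C@@H](C(C(=O)OC(C)(C)C)C(=O)OC(C)(C)C)[C@@H](O)[C@@H]1C2CO[Si](C)(C)C(C)(C)C | intermediate
15 | hydroxy ketone: cyclobutene-fused cyclohexanone, C6–OH, C8=O, C7 malonate cis to O6 | C=2[C@]1(C)CC(=O)[C@@H](C(C(=O)OC(C)(C)C)C(=O)OC(C)(C)C)[C@@H](O)[C@@H]1C2CO[Si](C)(C)C(C)(C)C | intermediate
16 | 1,3-anti diol: C8–OH trans to C6–OH and to the C7 malonate, cyclobutene still fused | C=2[C@]1(C)C[C@H](O)[C@@H](C(C(=O)OC(C)(C)C)C(=O)OC(C)(C)C)[C@@H](O)[C@@H]1C2CO[Si](C)(C)C(C)(C)C | intermediate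
17 | ring-opened diol: C10 vinyl and methyl, C5 3-(TBS-oxy)prop-1-en-2-yl, C5–C8 and C10 as in 27 | C=C[C@]1(C)C[C@H](O)[C@@H](C(C(=O)OC(C)(C)C)C(=O)OC(C)(C)C)[C@@H](O)[C@@H]1C(=C)CO[Si](C)(C)C(C)(C)C | intermediate
18 | (R)-2-(2,2-dimethyl-1,3-dioxolan-4-yl)ethanol | OCC[C@@H]1COC(C)(C)O1 | starting material
19 | (R)-2-(2,2-dimethyl-1,3-dioxolan-4-yl)acetaldehyde | O=CC[C@@H]1COC(C)(C)O1 | intermediate
20 | 2-[(4R)-2,2-dimethyl-1,3-dioxolan-4-yl]prop-2-enal | O=CC(=C)[C@@H]1COC(C)(C)O1 | intermediate
21 | 2-[(4R)-2,2-dimethyl-1,3-dioxolan-4-yl]prop-2-enoic acid | OC(=O)C(=C)[C@@H]1COC(C)(C)O1 | intermediate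
22 | C8 ester of 17 with acid 21 (C6–OH free, acetonide and primary TBS in place) | C=C[C@]1(C)C[C@H](OC(=O)C(=C)[C@@H]2COC(C)(C)O2)[C@@H](C(C(=O)OC(C)(C)C)C(=O)OC(C)(C)C)[C@@H](O)[C@@H]1C(=C)CO[Si](C)(C)C(C)(C)C | intermediate
23 | silyl ether bis(silyl ester): C6–OTBS, bis(tert-butyldimethylsilyl) malonate; acetonide and primary TBS ether in place | C=C[C@]1(C)C[C@H](OC(=O)C(=C)[C@@H]2COC(C)(C)O2)[C@@H](C(C(=O)O[Si](C)(C)C(C)(C)C)C(=O)O[Si](C)(C)C(C)(C)C)[C@@H](O[Si](C)(C)C(C)(C)C)[C@@H]1C(=C)CO[Si](C)(C)C(C)(C)C | intermediate
24 | C6-O-silyl malonic acid (C6–OTBS; acetonide and primary TBS ether in place) | C=C[C@]1(C)C[C@H](OC(=O)C(=C)[C@@H]2COC(C)(C)O2)[C@@H](C(C(=O)O)C(=O)O)[C@@H](O[Si](C)(C)C(C)(C)C)[C@@H]1C(=C)CO[Si](C)(C)C(C)(C)C | intermediate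
25 | C6-O-silyl acrylic acid (C11=C13, C12O2H; C6–OTBS; acetonide and primary TBS ether in place) | C=C[C@]1(C)C[C@H](OC(=O)C(=C)[C@@H]2COC(C)(C)O2)[C@@H](C(=C)C(=O)O)[C@@H](O[Si](C)(C)C(C)(C)C)[C@@H]1C(=C)CO[Si](C)(C)C(C)(C)C | intermediate
26 | triol acid (C3, C3', C4' hydroxyls free; C6–OTBS kept) | C=C[C@]1(C)C[C@H](OC(=O)C(=C)[C@@H](O)CO)[C@@H](C(=C)C(=O)O)[C@@H](O[Si](C)(C)C(C)(C)C)[C@@H]1C(=C)CO | intermediate
27 | 2-[(1S,2S,3S,4S,6S)-6-{[(3R)-3,4-dihydroxy-2-methylidenebutanoyl]oxy}-4-ethenyl-2-hydroxy-3-(3-hydroxyprop-1-en-2-yl)-4-methylcyclohexyl]prop-2-enoic acid | C=C[C@]1(C)C[C@H](OC(=O)C(=C)[C@@H](O)CO)[C@@H](C(=C)C(=O)O)[C@@H](O)[C@@H]1C(=C)CO | target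

**Step count**

Total: 18 steps. Longest linear sequence: 14 steps (steps 1, 2, 4–11, 15–18).

**Steps most likely to fail**

Step 4. The process at risk is face and turnover control: the pyranone carbonyl may hold the Lewis acid, conjugate addition may occur without ring closure, the cyclobutenone may open electrocyclically, or the face discrimination may be poor. The fallback sets out from 7 and 5 and gives up asymmetric catalysis for resolution. The uncatalysed cycloaddition under hydrostatic pressure (1.2 GPa, CH2Cl2, rt; a known mode for 2-pyranones with enones that keeps the CO2 bridge) should give the endo adduct as a racemate. This is 8 together with the mirror-image cycloadduct F1, which is removed by preparative chromatography on a cellulose tris(3,5-dimethylphenylcarbamate) phase. The route is rejoined at 8.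

Step 15. The process at risk is site selection between the two hindered ring hydroxyls, or slow acyl transfer to either. The fallback sets out from 15 and makes the C8–O bond by substitution instead of acylation. Reduction of 15 with LiBH(s-Bu)3 (THF, −78 °C) should take place anti to the C7 malonate and give the C8-epimeric syn diol F2. Ethenolysis as in step 11 gives the ring-opened C8-epimeric diol F3. Mitsunobu esterification of F3 with acid 21 (PPh3, diisopropyl azodicarboxylate, toluene, 0 °C → rt) should invert the less hindered C8 carbinol, displacement at C6 between two branched carbons being far slower. The route is rejoined at 22.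

Step 18. The process at risk is slow cleavage of the hindered C6 silyl ether, during which the freed cis-γ-hydroxy acid may close to the lactone on long exposure to the weakly acidic fluoride source. The fallback sets out from 22 and masks every hydroxyl with labile triethylsilyl groups instead of holding O6 alone under a robust one.
- Hydrolysis of 22 (AcOH/THF/H2O 3:1:1, 40 °C), carried out while the acid is still the di-tert-butyl malonate, should give the tetraol di-tert-butyl malonate F4.
- Et3SiOTf (8 equiv) and 2,6-lutidine (CH2Cl2, 0 °C → rt) should silylate the four hydroxyls and turn both tert-butyl esters into silyl esters, giving the hexakis(triethylsilyl) malonate F5.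
- Work-up with pH 7 buffer frees the tetra-O-triethylsilyl malonic acid F6.
- CH2=NMe2+ I− and Et3N (MeCN, rt → 40 °C) then give the tetra-O-triethylsilyl acrylic acid F7.
- Bu4NF/AcOH (1:1, THF, 0 °C; pH 5 buffer work-up) removes the four triethylsilyl ethers far faster than a hindered tert-butyldimethylsilyl ether would go.

The route is rejoined at 27.

**Further compounds**

F1 | step 4 | mirror-image cycloadduct (enantiomer of 8) | C2[C@@]1(C)[C@H]3C(O[Si](C)(C)C(C)(C)C)=C[C@H](OC3=O)[C@H]1C2=O
F2 | step 15 | C8-epimeric syn diol (C8 epimer of 16) | C=2[C@]1(C)C[C@@H](O)[C@@H](C(C(=O)OC(C)(C)C)C(=O)OC(C)(C)C)[C@@H](O)[C@@H]1C2CO[Si](C)(C)C(C)(C)C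
F3 | step 15 | ring-opened C8-epimeric diol (C8 epimer of 17) | C=C[C@]1(C)C[C@@H](O)[C@@H](C(C(=O)OC(C)(C)C)C(=O)OC(C)(C)C)[C@@H](O)[C@@H]1C(=C)CO[Si](C)(C)C(C)(C)C
F4 | step 18 | tetraol di-tert-butyl malonate (C3, C6, C3', C4' hydroxyls free) | C=C[C@]1(C)C[C@H](OC(=O)C(=C)[C@@H](O)CO)[C@@H](C(C(=O)OC(C)(C)C)C(=O)OC(C)(C)C)[C@@H](O)[C@@H]1C(=C)CO
F5 | step 18 | hexakis(triethylsilyl) malonate (four silyl ethers, two silyl esters) | C=C[C@]1(C)C[C@H](OC(=O)C(=C)[C@@H](O[Si](CC)(CC)CC)CO[Si](CC)(CC)CC)[C@@H](C(C(=O)O[Si](CC)(CC)CC)C(=O)O[Si](CC)(CC)CC)[C@@H](O[Si](CC)(CC)CC)[C@@H]1C(=C)CO[Si](CC)(CC)CC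
F6 | step 18 | tetra-O-triethylsilyl malonic acid | C=C[C@]1(C)C[C@H](OC(=O)C(=C)[C@@H](O[Si](CC)(CC)CC)CO[Si](CC)(CC)CC)[C@@H](C(C(=O)O)C(=O)O)[C@@H](O[Si](CC)(CC)CC)[C@@H]1C(=C)CO[Si](CC)(CC)CC
F7 | step 18 | tetra-O-triethylsilyl acrylic acid (C11=C13, C12O2H) | C=C[C@]1(C)C[C@H](OC(=O)C(=C)[C@@H](O[Si](CC)(CC)CC)CO[Si](CC)(CC)CC)[C@@H](C(=C)C(=O)O)[C@@H](O[Si](CC)(CC)CC)[C@@H]1C(=C)CO[Si](CC)(CC)CC
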